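**Strategy.** The route rests on opening ring A across C1–C10 and C4–C5 (ent-kaurane locants). The key step is an ester-tethered intramolecular Diels–Alder reaction of a penta-2,4-dienoate (C1–C4, C19) with the E-trisubstituted alkene C5=C10 of an allylic alcohol carried by the C/D bicyclo[3.2.1]octane. It exploits the cis relation, on ring A, of the C19 carboxyl (on C4) and the formyl carbon C6 (on C5), which can be tied as a temporary C19–O–C6 γ-lactone. One operation closes ring A and the lactone and creates quaternary C10 and C5, their relative configuration dictated by alkene geometry. C4 is methylated stereoconvergently afterwards, and the lactone is unmasked to acid and aldehyde.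

Key step: step 12

Remark (numbering): ent-kaurane locants are used throughout. Ring A = C1–C5 and C10; C6 = formyl carbon on C5; C7 = formyl carbon on C8. The C/D unit is the bicyclo[3.2.1]octane C8, C9, C11–C16 (C14 = one-carbon bridge, C15–C16 = two-carbon bridge). C17 = CH2OH on C16; C18 = methyl and C19 = carboxyl on C4; C20 = methyl on C10. Target = (4R,5S,8R,9S,10S,13R,16R).

Remark (assumption): half-ester 1, the enzymatic desymmetrisation product of the meso diester, is taken as a commercial, enantiopure starting material.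

**Step 1**
Reactants: 1 (1S,6R)-6-(methoxycarbonyl)cyclohex-3-ene-1-carboxylic acid
Product: 3 (3aR,7aS)-3a,4,7,7a-tetrahydro-2-benzofuran-1(3H)-one (cis-lactone), via lithium hydroxy-carboxylate 2 (not isolated)
Conditions: LiBEt3H (3.2 equiv), THF, 0 °C to rt; then 2 M HCl, rt
Reagents that add atoms: none
Why: Chemoselective hydride reduction of the methyl ester beside the inert lithium carboxylate, then acid-induced lactonisation, should make the former acid carbon the lactone carbonyl (future C7) and the former ester carbon the O–CH2 (future C10) without touching either stereocentre.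

**Step 2**
Reactants: 3 cis-lactone; 4 2,3-dibromopropene
Product: 6 (3aR,7aR)-7a-(2-bromoprop-2-en-1-yl)-3a,4,7,7a-tetrahydro-2-benzofuran-1(3H)-one, via lithium enolate 5 (not isolated)
Conditions: LiN(i-Pr)2, THF, −78 °C; then 4, −78 to −20 °C
Reagents that add atoms: none
Why: Enolate alkylation at the ring-fusion carbon of a cis-fused bicyclic γ-lactone should occur on the convex face, so the bromoallyl group (C15–C17) enters cis to H-9 and the quaternary C8 is set relative to C9.

**Step 3**
Reactants: 6 bromoallyl lactone
Product: 7 tricyclic lactone (16-methylene bicyclo[3.2.1]octane C/D unit with the C7(=O)–O–C10H2 lactone across C8–C9)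
Conditions: Bu3SnH (1.3 equiv), AIBN (cat.), benzene (0.02 M), 80 °C
Reagents that add atoms: none
Why: A 5-exo-trig vinyl radical cyclisation (the C16 radical adds to C13 of the ring alkene) should close ring D, and the new bridge can only form cis to C15, which sets C13.

**Step 4**
Reactants: 7 tricyclic lactone
Product: 8 16,17-diol lactone
Conditions: OsO4 (2 mol %), N-methylmorpholine N-oxide, acetone/H2O, rt
Reagents that add atoms: N-methylmorpholine N-oxide, C[N+]1([O-])CCOCC1; water, O
Why: Catalytic syn-dihydroxylation (Upjohn conditions) should occur on the exo face of the two-carbon bridge, the endo face being shielded by the C11 methylene, which places the tertiary C16 hydroxyl on the side of the C14 bridge as in the target.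

**Step 5**
Reactants: 8 diol lactone
Product: 9 acetonide lactone
Conditions: 2,2-dimethoxypropane, PPTS (cat.), CH2Cl2, rt
Reagents that add atoms: 2,2-dimethoxypropane, COC(C)(C)OC
Why: Acid-catalysed transketalisation should mask the 16,17-diol as a dioxolane that survives all later basic, reductive and thermal steps.

**Step 6**
Reactants: 9 acetonide lactone
Product: 10 1,4-diol (C7H2OH on C8 and C10H2OH on C9)
Conditions: LiAlH4, THF, 0 °C to rt; aqueous NaOH work-up
Reagents that add atoms: none
Why: Hydride reduction of the lactone to the diol frees C10 for oxidation and brings C7 to the alcohol level.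

**Step 7**
Reactants: 10 1,4-diol
Product: 12 γ-lactol (C10 hemiacetal closed onto the C7 oxygen), via hydroxy aldehyde 11 (not isolated)
Conditions: IBX (1.2 equiv), DMSO, rt
Reagents that add atoms: none
Why: IBX oxidation of a 1,4-diol should stop at the γ-lactol, and the C10 carbinol on a CH carbon should react before the neopentyl C7 carbinol on the quaternary bridgehead.

**Step 8**
Reactants: 12 γ-lactol
Product: 13 alkynol (C9–C10≡C5H and free C7H2OH)
Conditions: dimethyl (1-diazo-2-oxopropyl)phosphonate, K2CO3, MeOH, 0 °C to rt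
Reagents that add atoms: dimethyl (1-diazo-2-oxopropyl)phosphonate, CC(=O)C(=[N+]=[N-])P(=O)(OC)OC
Why: Ohira–Bestmann (Seyferth–Gilbert) homologation of the lactol, which reacts as a masked aldehyde through its ring-chain tautomer (the open form 11 of step 7), should give the terminal alkyne, with capture of the formyl group expected to outpace enolisation at C9, which is flanked by the quaternary C8.

**Step 9**
Reactants: 13 alkynol
Product: 14 benzyl ether alkyne
Conditions: NaH, benzyl bromide, Bu4NI (cat.), THF, 0 °C to rt
Reagents that add atoms: benzyl bromide, BrCc1ccccc1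
Why: Williamson etherification protects the C7 hydroxyl with a group that is removed later in the hydrogenation step at no extra cost.

**Step 10**
Reactants: 14 benzyl ether alkyne
Product: 16 (E)-allylic alcohol (C9–C10(CH3)=C5H–C6H2OH), via alkenylalane 15 (not isolated)
Conditions: Me3Al (3 equiv), Cp2ZrCl2 (0.25 equiv), H2O (1 equiv), CH2Cl2, −20 to 0 °C; then (CH2O)n, THF, 0 °C to rt
Reagents that add atoms: trimethylaluminium, C[Al](C)C; formaldehyde (from paraformaldehyde), C=O
Why: Zirconium-catalysed syn-carboalumination (Negishi) should deliver methyl to C10 and aluminium to C5, and hydroxymethylation with retention then fixes the E alkene with C6 cis to C20.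

**Step 11**
Reactants: 16 (E)-allylic alcohol; 17 (E)-penta-2,4-dienoic acid
Product: 18 trienyl ester (penta-2,4-dienoate of 16)
Conditions: DCC, DMAP (cat.), CH2Cl2, 0 °C to rt
Reagents that add atoms: none
Why: Steglich esterification of the unhindered primary allylic alcohol installs the diene and the three-atom tether C19–O–C6 in one operation.

**Step 12**
Reactants: 18 trienyl ester
Product: 19 Diels–Alder adduct (ring A cyclohexene with C2=C3 fused to the C19–O–C6 γ-lactone; C4 epimer mixture)
Conditions: BHT (cat.), 1,2-dichlorobenzene (0.01 M), 200 °C, sealed tube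
Reagents that add atoms: none
Why: Thermal, concerted but asynchronous [4+2] cycloaddition in which the electron-poor dienoate (C1=C2–C3=C4) adds suprafacially to the electron-rich trisubstituted alkene C5=C10, the closest known reaction type being the ester-tethered type 1 intramolecular Diels–Alder reaction of dienoates of allylic alcohols. Ring A (six-membered) is closed by the cycloaddition itself through the new bonds C1–C10 and C4–C5, and the γ-lactone (five-membered, C4–C19–O–C6–C5) is closed by the three-atom tether, which also enforces the fused regiochemistry. C5 and C10 are created stereospecifically, because the E geometry of the alkene puts C6 and the methyl C20 cis on ring A, as in the target. The configuration of the new quaternary C10 relative to C9 depends on π-facial selectivity, which the C/D unit is expected to secure: the diene should add anti to the quaternary bridgehead C8 in the rotamer that keeps the compact methyl C20, and not the tether-bearing C5, over ring C, which is the arrangement of the ent-kaurane skeleton itself. C4 is formed as an epimer mixture (endo and exo orientation of the tether), which is of no consequence because both epimers give the same enolate in step 13. Dilution and BHT should suppress dienoate oligomerisation, and the dienoate has no cis alkyl group that could divert it into a 1,5-hydrogen shift.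

**Step 13**
Reactants: 19 Diels–Alder adduct
Product: 21 C4-methylated cis-fused lactone, via lithium dienolate 20 (not isolated)
Conditions: LiN(i-Pr)2, THF/DMPU, −78 °C; then MeI, −78 to −30 °C
Reagents that add atoms: iodomethane, CI
Why: Stereoconvergent enolate alkylation: both C4 epimers give the same dienolate, and iodomethane should attack the α-carbon C4 on the face anti to the 1,3-related methyl C20, keeping the lactone cis-fused so that C19 ends cis to C6 and C20.

**Step 14**
Reactants: 21 methylated lactone
Product: 22 saturated lactone with free C7H2OH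
Conditions: H2 (1 atm), Pd/C (10 %), EtOAc/EtOH, rt
Reagents that add atoms: none
Why: Heterogeneous hydrogenation should saturate C2=C3 and cleave the benzyl ether in the same operation, while lactone and acetonide are inert.

**Step 15**
Reactants: 22 saturated lactone
Product: 24 4-methoxybenzyl ester diol (C6H2OH and C7H2OH free), via potassium carboxylate 23 (not isolated)
Conditions: KOH, MeOH/H2O, 65 °C; CO2 to pH 8–9, evaporate; 4-methoxybenzyl chloride, DMF, rt
Reagents that add atoms: potassium hydroxide, [K+].[OH-]; 4-methoxybenzyl chloride, COc1ccc(CCl)cc1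
Why: Saponification opens the lactone and O-alkylation of the carboxylate without exposure to acid should trap the open form as an ester before it can relactonise.

**Step 16**
Reactants: 24 ester diol
Product: 25 dialdehyde 4-methoxybenzyl ester (C6 and C7 formyl groups; acetonide intact)
Conditions: Dess–Martin periodinane (2.5 equiv), NaHCO3, CH2Cl2, 0 °C to rt
Reagents that add atoms: none
Why: Buffered Dess–Martin oxidation should convert both primary alcohols to aldehydes under non-epimerising conditions, C7 being non-enolisable and C5 protected by the buffer.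

**Step 17**
Reactants: 25 dialdehyde ester
Product: 26 target (4R,5S,8R,9S,10S,13R,16R)-16,17-dihydroxy-6,7-dioxo-6,7-seco-ent-kauran-19-oic acid
Conditions: TFA/H2O/CH2Cl2 (2:1:8), 0 °C to rt
Reagents that add atoms: none
Why: Acidolysis should remove the 4-methoxybenzyl ester (benzylic C–O cleavage) and hydrolyse the terminal acetonide together, under conditions mild enough to leave the C5 stereocentre alone.

**Compound list**

1 | (1S,6R)-6-(methoxycarbonyl)cyclohex-3-ene-1-carboxylic acid | OC(=O)[C@H]1CC=CC[C@H]1C(=O)OC | starting material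
2 | lithium (1S,6R)-6-(hydroxymethyl)cyclohex-3-ene-1-carboxylate | [Li+].[O-]C(=O)[C@H]1CC=CC[C@H]1CO | intermediate (not isolated)
3 | (3aR,7aS)-3a,4,7,7a-tetrahydro-2-benzofuran-1(3H)-one, cis-fused | C1[C@@H]2CC=CC[C@@H]2C(=O)O1 | intermediate
4 | 2,3-dibromopropene | C=C(Br)CBr | starting material
5 | lithium enolate of 3 | C1[C@@H]2CC=CCC2=C(O[Li])O1 | intermediate (not isolated)
6 | (3aR,7aR)-7a-(2-bromoprop-2-en-1-yl)-3a,4,7,7a-tetrahydro-2-benzofuran-1(3H)-one, cis-fused | C1[C@@H]2CC=CC[C@@]2(C(=O)O1)CC(Br)=C | intermediate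
7 | tricyclic lactone, (8R,9R,13R): 16-methylene bicyclo[3.2.1]octane with C7(=O)–O–C10H2 lactone cis-fused at C8–C9 | C1[C@@H]2CC[C@@H]3C[C@@]2(C(=O)O1)CC3=C | intermediate
8 | 16,17-diol of 7, C16–OH on the face of the C14 bridge | C1[C@@H]2CC[C@@H]3C[C@@]2(C(=O)O1)C[C@]3(O)CO | intermediate
9 | 16,17-acetonide of 8 | C1[C@@H]2CC[C@@H]3C[C@@]2(C(=O)O1)C[C@]3(OC(C)(C)O4)C4 | intermediate
10 | 1,4-diol: C/D acetonide with C7H2OH on C8 and C10H2OH on C9 | OC[C@@H]1CC[C@@H]2C[C@@]1(CO)C[C@]2(OC(C)(C)O3)C3 | intermediate
11 | hydroxy aldehyde: C10 formyl on C9, C7H2OH on C8 | O=C[C@@H]1CC[C@@H]2C[C@@]1(CO)C[C@]2(OC(C)(C)O3)C3 | intermediate (not isolated)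
12 | γ-lactol: C10H(OH)–O–C7H2 across C9–C8, anomer mixture | OC1[C@@H]2CC[C@@H]3C[C@@]2(CO1)C[C@]3(OC(C)(C)O4)C4 | intermediate
13 | alkynol: ethynyl (C10≡C5) on C9, C7H2OH on C8 | C#C[C@@H]1CC[C@@H]2C[C@@]1(CO)C[C@]2(OC(C)(C)O3)C3 | intermediate
14 | benzyl ether of 13 | C#C[C@@H]1CC[C@@H]2C[C@@]1(COCc4ccccc4)C[C@]2(OC(C)(C)O3)C3 | intermediate
15 | (E)-alkenyl(dimethyl)alane: Al on C5 cis to methyl C20 | C[Al](C)/C=C(\C)[C@@H]1CC[C@@H]2C[C@@]1(COCc4ccccc4)C[C@]2(OC(C)(C)O3)C3 | intermediate (not isolated)
16 | (E)-allylic alcohol: C9–C10(CH3)=C5H–C6H2OH | OC/C=C(\C)[C@@H]1CC[C@@H]2C[C@@]1(COCc4ccccc4)C[C@]2(OC(C)(C)O3)C3 | intermediate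
17 | (E)-penta-2,4-dienoic acid | OC(=O)/C=C/C=C | starting material
18 | trienyl ester: (E)-penta-2,4-dienoate of 16 | C=C/C=C/C(=O)OC/C=C(\C)[C@@H]1CC[C@@H]2C[C@@]1(COCc4ccccc4)C[C@]2(OC(C)(C)O3)C3 | intermediate
19 | Diels–Alder adduct: ring A cyclohexene (C2=C3) fused to C19–O–C6 γ-lactone, (5R,10S), C4 epimer mixture | C[C@@]1([C@@H]2CC[C@@H]3C[C@@]2(COCc4ccccc4)C[C@]3(OC(C)(C)O6)C6)CC=CC5C(=O)OC[C@@H]15 | intermediate
20 | lithium dienolate of 19 | C[C@@]1([C@@H]2CC[C@@H]3C[C@@]2(COCc4ccccc4)C[C@]3(OC(C)(C)O6)C6)CC=CC5=C(O[Li])OC[C@@H]15 | intermediate (not isolated)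
21 | C4-methylated cis-fused lactone (C18 methyl trans to C6 and C20) | C[C@@]1([C@@H]2CC[C@@H]3C[C@@]2(COCc4ccccc4)C[C@]3(OC(C)(C)O6)C6)CC=C[C@@]5(C)C(=O)OC[C@@H]15 | intermediate
22 | saturated lactone with free C7H2OH | C[C@@]1([C@@H]2CC[C@@H]3C[C@@]2(CO)C[C@]3(OC(C)(C)O4)C4)CCC[C@@]5(C)C(=O)OC[C@@H]15 | intermediate
23 | potassium 19-carboxylate with C6H2OH and C7H2OH | C[C@@]1([C@@H]2CC[C@@H]3C[C@@]2(CO)C[C@]3(OC(C)(C)O4)C4)CCC[C@@](C)(C(=O)[O-])[C@H]1CO.[K+] | intermediate (not isolated)
24 | 4-methoxybenzyl 19-ester, 6,7-diol | C[C@@]1([C@@H]2CC[C@@H]3C[C@@]2(CO)C[C@]3(OC(C)(C)O4)C4)CCC[C@@](C)(C(=O)OCc5ccc(OC)cc5)[C@H]1CO | intermediate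
25 | 4-methoxybenzyl 19-ester, 6,7-dialdehyde, 16,17-acetonide | C[C@@]1([C@@H]2CC[C@@H]3C[C@@]2(C=O)C[C@]3(OC(C)(C)O4)C4)CCC[C@@](C)(C(=O)OCc5ccc(OC)cc5)[C@H]1C=O | intermediate
26 | (4R,5S,8R,9S,10S,13R,16R)-16,17-dihydroxy-6,7-dioxo-6,7-seco-ent-kauran-19-oic acid | C[C@@]1([C@@H]2CC[C@@H]3C[C@@]2(C=O)C[C@]3(O)CO)CCC[C@@](C)(C(=O)O)[C@H]1C=O | target

**Step count.** Total: 17 steps. Longest linear sequence: 17 steps (1 to 26); 4 and 17 are purchased.

**Steps most likely to fail**

Step 12. The remote C9 centre may discriminate the two alkene faces poorly, and the s-trans ester may make the cycloaddition sluggish; either would erode the C10 configuration. The fallback uses known chemistry and moves facial control to a temporary allylic stereocentre. It sets out from 14. Carboalumination as in step 10 and coupling of alkenylalane 15 with benzyloxyacetyl chloride under Pd(PPh3)4 catalysis should give enone F1. Corey–Bakshi–Shibata reduction with the (S)-oxazaborolidine and catecholborane, the alkenyl group acting as the large substituent, should give (6S)-allylic alcohol F2, and esterification with 17 gives trienyl ester F3. In its intramolecular Diels–Alder reaction, A(1,3) strain between the C6 substituents and the cis methyl C20 holds H-6 in the alkene plane, so the O6-tethered diene can reach only the required face, giving adduct F4. Methylation (LiN(i-Pr)2, MeI) gives lactone F5. Hydrogenation over Pd/C (alkene and both benzyl ethers) gives diol lactone F6. KOH then 4-methoxybenzyl chloride gives triol ester F7. NaIO4 cleaves the C6 glycol, the extra carbon leaving as formaldehyde, to give hydroxy aldehyde F8. Dess–Martin oxidation of the C7 alcohol rejoins the route at 25.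

Step 15. The γ-lactone may re-close from the free γ-hydroxy ester during isolation or the following oxidation. The fallback sets out from 22. Saponification and carboxylate alkylation are run as in step 15 (23 and 24 not isolated) and followed in the same flask by TESCl/imidazole, giving bis(triethylsilyl) ether F9, which cannot lactonise. Swern conditions ((COCl)2, DMSO, then Et3N) oxidise primary triethylsilyl ethers directly to aldehydes and should deliver 25, where the route is rejoined.

Step 7. Oxidation may occur at the neopentyl C7 carbinol, or proceed past the lactol. The fallback sets out from 10. TEMPO (cat.)/PhI(OAc)2 deliberately drives the diol to the γ-lactone; the bulky oxoammonium oxidant should attack the less hindered C10 carbinol, giving transposed lactone F10 (C10 carbonyl, C7H2–O). Reduction with i-Bu2AlH at −78 °C then returns to the route at lactol 12.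

**Further compounds**

F1 | step 12 | enone: BnOCH2–C6(=O)–C5H=C10(CH3)–C9, E | O=C(COCc1ccccc1)/C=C(\C)[C@@H]2CC[C@@H]3C[C@@]2(COCc4ccccc4)C[C@]3(OC(C)(C)O5)C5
F2 | step 12 | (6S)-allylic alcohol | O[C@H](COCc1ccccc1)/C=C(\C)[C@@H]2CC[C@@H]3C[C@@]2(COCc4ccccc4)C[C@]3(OC(C)(C)O5)C5
F3 | step 12 | (E)-penta-2,4-dienoate of F2 | C=C/C=C/C(=O)O[C@H](COCc1ccccc1)/C=C(\C)[C@@H]2CC[C@@H]3C[C@@]2(COCc4ccccc4)C[C@]3(OC(C)(C)O5)C5
F4 | step 12 | Diels–Alder adduct with benzyloxymethyl on C6, C4 epimer mixture | C[C@@]1([C@@H]2CC[C@@H]3C[C@@]2(COCc4ccccc4)C[C@]3(OC(C)(C)O6)C6)CC=CC5C(=O)O[C@H](COCc7ccccc7)[C@@H]15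
F5 | step 12 | C4-methylated lactone with benzyloxymethyl on C6 | C[C@@]1([C@@H]2CC[C@@H]3C[C@@]2(COCc4ccccc4)C[C@]3(OC(C)(C)O6)C6)CC=C[C@@]5(C)C(=O)O[C@H](COCc7ccccc7)[C@@H]15
F6 | step 12 | saturated lactone with hydroxymethyl on C6 and free C7H2OH | C[C@@]1([C@@H]2CC[C@@H]3C[C@@]2(CO)C[C@]3(OC(C)(C)O4)C4)CCC[C@@]5(C)C(=O)O[C@H](CO)[C@@H]15
F7 | step 12 | 4-methoxybenzyl 19-ester triol (C6 glycol and C7H2OH) | C[C@@]1([C@@H]2CC[C@@H]3C[C@@]2(CO)C[C@]3(OC(C)(C)O4)C4)CCC[C@@](C)(C(=O)OCc5ccc(OC)cc5)[C@H]1[C@H](O)CO
F8 | step 12 | 4-methoxybenzyl 19-ester, C6 aldehyde, C7H2OH | C[C@@]1([C@@H]2CC[C@@H]3C[C@@]2(CO)C[C@]3(OC(C)(C)O4)C4)CCC[C@@](C)(C(=O)OCc5ccc(OC)cc5)[C@H]1C=O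
F9 | step 15 | 4-methoxybenzyl 19-ester, 6,7-bis(triethylsilyl) ether | C[C@@]1([C@@H]2CC[C@@H]3C[C@@]2(CO[Si](CC)(CC)CC)C[C@]3(OC(C)(C)O4)C4)CCC[C@@](C)(C(=O)OCc5ccc(OC)cc5)[C@H]1CO[Si](CC)(CC)CC
F10 | step 7 | transposed γ-lactone: C10(=O)–O–C7H2 across C9–C8 | O=C1[C@@H]2CC[C@@H]3C[C@@]2(CO1)C[C@]3(OC(C)(C)O4)C4
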